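## The problem

Epoxypholamin A (20) is a trans-fused drim-7-ene decalin with four stereocentres (C4, C5, C9, C10), a 4α-hydroxymethyl group and a trisubstituted C7=C8 alkene, whose C9 carries a methylene (C11) bonded to C1' of an epoxyquinol ring; that ring is numbered here C1' (quaternary oxirane carbon), C2' (oxirane CH), C3' (ketone), C4' (alkene carbon bearing the second hydroxymethyl group), C5' (alkene CH) and C6' (carbinol). The decalin stereocentres come as a set, and a 4α-oxygenated carbon plus a two-carbon appendage on C9 is the pattern of levopimaric acid (1) after cleavage of its diene ring, so this half is a chiral-pool problem. The three contiguous stereocentres C1', C2' and C6' are separated from the decalin by the freely rotating C11 methylene, so the decalin cannot be relied on to control them; the first of them must be set under reagent control and in the right absolute sense, because an error gives a diastereomer of 20. Within the ring, however, C6' can control the other two: the oxirane oxygen is trans to the C6' oxygen, the relationship expected when a nucleophilic oxidant adds to a C1'=C2' enone from the face opposite a bulky C6' ether. The fragile groups are the epoxy enone with its γ-carbinol (base can open the oxirane through the dienolate and aromatise the ring, acid can open it directly), the allylic primary alcohol, and the electron-rich C7=C8 alkene, which rules out peracids, singlet oxygen, osmium reagents and strong acid once it is in place and therefore any electrophilic route to the oxirane. The feature that opens the problem is that C1', once the oxirane is traced back to an enone, is a carbonyl-level carbon flanked by C11 and the oxygenated C6': the ring C1'–C6' can be annulated onto the ketone C11–C1'(=O)–C6'H2–OR (11) with the four-carbon enone 12 supplying C2'–C5', and C6' is then the only stereocentre the annulation has to create. What remains, the C4'=C5' unsaturation and the C4' hydroxymethyl group, has to be added late and under mild conditions to a base-sensitive epoxy ketone.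

## Retrosynthesis

The last bonds to be cut are the two O–Si bonds of bis-silyl ether 19. Releasing the three hydroxyl groups only at the end keeps the polar, base-sensitive epoxyquinol out of every C–C bond-forming step, and the same silyl group on both oxygens makes this one operation. The forward step must remove a hindered primary and a secondary silyl ether without opening the oxirane.

Cutting the C4'–CH2OH bond of 19 leads to epoxy enone 18 and formaldehyde (9). The neighbouring option, carrying this carbon through the annulation on the enone partner, would put an extra stereocentre and an α-substituent into the key step; attaching it to the α-carbon of the finished enone touches no stereocentre. The forward reaction is an α-hydroxymethylation of a γ-oxygenated enone and needs a nucleophilic catalyst mild enough for the oxirane.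

The C4'=C5' double bond of 18 is removed next, by way of silyl enol ether 17, to give the saturated epoxy ketone 16. Introducing this unsaturation after the oxirane, and not epoxidising a cross-conjugated dienone, means that the epoxidation meets only one enone double bond. The forward steps need enolisation of 16 toward C4' only, which the oxirane on the other side ensures.

Cutting both C–O bonds of the oxirane gives enone 15 and removes two of the three ring stereocentres. A nucleophilic epoxidation is preferred to a directed or electrophilic one because it cannot touch the C7=C8 alkene and because its facial selectivity is dictated by the adjacent C6' silyl ether. The forward reaction must add hydroperoxide to the fully substituted C1' anti to that ether.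

Enone 15 is cut at C5'–C6' and C1'=C2', which opens the ring to the acyclic α-silyloxy ketone 11 and methyl vinyl ketone (12); the conjugate adduct 13 and ketol 14 lie on the forward path. Breaking C11–C1' instead would need a hindered drimenyl C11 organometallic and a separately made chiral cyclohexenone and would waste the carbon that 1 delivers at the right oxidation level; a cut at C4'=C5' leaves three stereocentres to an open-chain precursor. The chosen cut reduces the quinol ring to a ketone without ring stereocentres and a commodity enone. It asks the forward reaction for enamine formation on the oxygenated side of 11, one catalyst-controlled C–C bond at C6', and ring closure through the methyl-ketone carbon.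

Ketone 11 is the silyl ether of hydroxymethyl ketone 10, which is cut at C1'–C6' into aldehyde 8 and formaldehyde (9), the aldehyde carbon acting as an acyl anion equivalent. Homologation of the corresponding acid through a diazoketone would cost three or four steps and pass through a carbenoid placed to cyclopropanate the C7=C8 alkene; the catalytic cross-acyloin reaction forms the same bond in one step. The forward reaction must favour the crossed product over self-condensation of either aldehyde.

Aldehyde 8 is taken back to methyl ester 7, and the C8–CH3 bond of 7 is cut through enol triflate 6 to keto ester 5. Cross-coupling of a regiodefined enol triflate is preferred to organometallic addition and dehydration, which would give a mixture of double-bond isomers. The ester is the form of C12 that survives enolate and cuprate chemistry and is one reduction away from the aldehyde. The forward sequence needs kinetic enolisation of 5 toward C7.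

Keto ester 5 holds C8 as a ketone and C12 as an ester, the termini left when the C8=C14 and C12=C13 double bonds of a levopimarane diene are cleaved (aldehyde 4 being the first-formed C12 terminus). It is therefore traced to silyl ether 3, alcohol 2 and levopimaric acid (1). Against a de novo polyene cyclisation, this delivers all four decalin stereocentres, the 4α-oxygenated carbon and the C11–C12 unit from one commercial compound; reducing and protecting the carboxyl group first means no carbonyl differentiation is needed later. The forward cleavage must cut both double bonds of the conjugated diene and leave the new termini at different oxidation levels.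

## Roads not taken

Alternative 1: Chiral-ketal-directed epoxidation of a quinone monoketal.
- **Cut:** again the oxirane, but on a ring that already holds all six carbons and the C4' hydroxymethyl carbon: the cross-conjugated C6' ketone A1, whose C3' carbonyl is masked as the threo-hydrobenzoin ketal (diol enantiomer chosen for the required oxirane configuration) and which would arise by oxidative dearomatisation.
- **Forward key step:** tert-butyl hydroperoxide and base add to C2', the β-carbon next to the chiral ketal, and the enolate closes at C1' to give A2.
- **Merits:** the route is convergent and the C2-symmetric ketal sits beside the attacked carbon. The hydroxymethyl group never has to be added to a base-sensitive epoxy enone; in this respect it is better than the chosen plan.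
- **Weak points:**
  - C6' is still a ketone in A2 and must be reduced with hydride arriving from the oxirane face, a second diastereoselective event that the ketal does not secure.
  - The hydrobenzoin ketal must then be hydrolysed with acid next to an oxirane and in the presence of the C7=C8 alkene.
  - A1 offers two enone double bonds to the oxidant.
  - Joining the ring to the decalin needs a C11–C1' bond from a hindered drimenyl C11 partner, which discards the carbon that 1 provides.
- **Comparison:** against the greater convergence, the chosen plan sets a stereocentre (C6') made once by a catalyst and kept to the end, no late acid step, and a ring built on a carbon the starting material already supplies.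

Alternative 2: Singlet-oxygen cycloaddition relayed from C4'.
- **Cut:** the two C–O bonds at C3' and C6', traced to photo-oxygenation of the cyclohexa-1,3-diene A3, which carries the silyloxymethyl group on a stereogenic C4'.
- **Forward key step:** singlet oxygen adds across C3' and C6' anti to that substituent to give the endoperoxide A4; base-induced Kornblum–DeLaMare rearrangement would then have to deliver the C3' ketone and the C6' hydroxyl.
- **Merits:** both ring oxygens arrive in one metal-free step, and the C4' carbon is present from the start, so no late hydroxymethylation is needed; here it matches alternative 1 and beats the chosen plan.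
- **Weak points:**
  - Singlet oxygen undergoes the ene reaction with trisubstituted alkenes such as C7=C8 at rates comparable to the cycloaddition, so chemoselectivity cannot be assumed.
  - The rearrangement of A4 can remove either bridgehead hydrogen, and only one regiochemical outcome is useful.
  - A3 needs its own enantioselective synthesis for a stereocentre that is destroyed when C4'=C5' is introduced.
  - The nucleophilic epoxidation and the dehydrogenation still follow.
- **Comparison:** it is not shorter than the chosen plan, which uses only nucleophilic oxidants compatible with the decalin alkene and creates no sacrificial stereocentre; the chosen plan pays for this with the late Baylis–Hillman step.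

Alternative 3: Ring-closing metathesis of an open-chain epoxy dienone.
- **Cut:** the C4'=C5' double bond; the open-chain epoxy dienone A5 carries a vinyl group on C6' and a 2-(silyloxymethyl)vinyl ketone at C3'.
- **Forward key step:** a second-generation Grubbs catalyst closes the ring to A6, the tris-silyl ether of 20.
- **Merits:** the endgame is shorter and gentler than the one chosen here: only desilylation remains, and no dehydrogenation or hydroxymethylation of an epoxy enone is needed. Each stereocentre of A5 would be set by a reaction with a long record (asymmetric epoxidation, substrate-controlled carbonyl addition), which is more secure than an enamine-catalysed conjugate addition on a new ketone.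
- **Weak points:**
  - A5 must hold C1', C2' and C6' as three contiguous stereocentres in open-chain form, each set in a separate operation and with the quaternary oxirane carbon among them, so the route to A5 is long and linear.
  - The metathesis joins an electron-poor 1,1-disubstituted alkene to an allylic silyl ether next to a quaternary centre, a slow combination that needs forcing conditions on an α,β-epoxy ketone.
- **Comparison:** the chosen plan answers with economy: one stereocentre made by catalysis, the other two relayed from it, and the six-membered ring assembled from two simple components.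

Key step: step 9

Conventions: TBS = tert-butyl(dimethyl)silyl. Dec = (1S,4aR,5R,8aR)-5-(TBSO-methyl)-2,5,8a-trimethyl-1,4,4a,5,6,7,8,8a-octahydronaphthalen-1-yl, the silylated decalin unit (its C1, C2, C4a, C5 and C8a are drimane C9, C8, C5, C4 and C10). Compounds 1–3 carry abietane locants (C18 is the 4α carbon).

Assumption: commercial levopimaric acid is the natural levorotatory enantiomer drawn as 1, which has the decalin configuration of 20.

Assumption: the L-amino acid catalyst of step 9 is assigned to the 6'R product on the acid-directed Z-enamine model; if the sense proves opposite, the D-enantiomer is used and nothing else changes.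

## Steps

Step 1
Reactants: 1 levopimaric acid
Product: 2 levopimarol (abieta-8(14),12-dien-18-ol)
Conditions: LiAlH4, THF, 0 °C to reflux
Reagents that add atoms: none
Why: Hydride reduction of the carboxylic acid to the primary alcohol; the conjugated diene is inert to LiAlH4 and no stereocentre is touched, and the basic work-up avoids acid isomerisation of the diene.

Step 2
Reactants: 2 levopimarol
Product: 3 18-(TBSO)abieta-8(14),12-diene
Conditions: TBSCl, imidazole, DMF, rt
Reagents that add atoms: tert-butyl(dimethyl)silyl chloride, CC(C)(C)[Si](C)(C)Cl
Why: Standard silylation of a primary alcohol through the N-silylimidazolium; protecting the C18 oxygen now removes the only carbonyl that would later need to be told apart from C8 and C12.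

Step 3
Reactants: 3 18-(TBSO)abieta-8(14),12-diene
Product: 5 methyl 2-[(1R,4aR,5R,8aS)-5-(TBSO-methyl)-5,8a-dimethyl-2-oxodecahydronaphthalen-1-yl]acetate, via keto aldehyde 4 (not isolated)
Conditions: O3, NaOH (2.5 M in MeOH), CH2Cl2, −78 °C
Reagents that add atoms: ozone, [O-][O+]=O; methanol, CO
Why: Ozonolysis in alkaline methanol cleaves both double bonds of the cisoid diene; the fully substituted C8 terminus becomes the ketone, while the C12 terminus passes through aldehyde 4, whose methyl hemiacetal is oxidised in the flask to the ester, so the two new carbonyl groups emerge differentiated. C9, now α to the ketone, keeps its equatorial side chain, which is also the thermodynamically preferred arrangement on the trans-decalin.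

Step 4
Reactants: 5 keto ester
Product: 6 methyl 2-[(1R,4aR,5R,8aS)-5-(TBSO-methyl)-5,8a-dimethyl-2-(trifluoromethanesulfonyloxy)-1,4,4a,5,6,7,8,8a-octahydronaphthalen-1-yl]acetate
Conditions: KN(SiMe3)2, THF, −78 °C; then PhNTf2, −78 to 0 °C
Reagents that add atoms: N-phenylbis(trifluoromethanesulfonimide), O=S(=O)(N(c1ccccc1)S(=O)(=O)C(F)(F)F)C(F)(F)F
Why: Kinetic deprotonation of the C8 ketone takes the unhindered C7 methylene and not the C9 methine flanked by the quaternary C10, and the ester α-protons are several pK units less acidic; O-triflation of the enolate fixes the future double bond at C7=C8.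

Step 5
Reactants: 6 enol triflate
Product: 7 methyl 2-Dec-acetate
Conditions: Me2CuLi (from CuI and MeLi), THF, −20 to 0 °C
Reagents that add atoms: lithium dimethylcuprate, [Li+].C[Cu-]C
Why: Coupling of an enol triflate with a lithium dialkylcuprate (McMurry–Scott) replaces the triflate by methyl without moving the double bond; the ester does not react with the cuprate at this temperature.

Step 6
Reactants: 7 methyl 2-Dec-acetate
Product: 8 2-Dec-acetaldehyde
Conditions: iBu2AlH (1.1 equiv), CH2Cl2, −78 °C; aqueous potassium sodium tartrate work-up
Reagents that add atoms: none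
Why: Partial reduction of an ester: the tetrahedral aluminium hemiacetal is stable at −78 °C and collapses to the aldehyde only on work-up; the silyl ether and the alkene are inert.

Step 7
Reactants: 8 2-Dec-acetaldehyde; 9 formaldehyde (charged as paraformaldehyde)
Product: 10 1-hydroxy-3-Dec-propan-2-one
Conditions: 3-ethylbenzothiazolium bromide (10 mol %), iPr2NEt (20 mol %), THF, 60 °C
Reagents that add atoms: none
Why: Thiazol-2-ylidene-catalysed cross-acyloin (formoin-type) condensation: the Breslow intermediate of the aliphatic aldehyde adds to formaldehyde, the most electrophilic and least hindered acceptor, and releases the 1-hydroxy-2-ketone. This forms the C1'–C6' bond in one catalytic step and creates no stereocentre.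

Step 8
Reactants: 10 1-hydroxy-3-Dec-propan-2-one
Product: 11 1-(TBSO)-3-Dec-propan-2-one
Conditions: TBSCl, imidazole, CH2Cl2, 0 °C to rt
Reagents that add atoms: tert-butyl(dimethyl)silyl chloride, CC(C)(C)[Si](C)(C)Cl
Why: Silylation of the primary alcohol; the resulting α-silyloxy ketone is the donor type known to form Z-enamines with primary amines, and the bulky ether later directs the epoxidation.

Step 9
Reactants: 11 1-(TBSO)-3-Dec-propan-2-one; 12 methyl vinyl ketone
Product: 15 (4R)-3-(Dec-methyl)-4-(TBSO)cyclohex-2-en-1-one, via Michael adduct 13 (not isolated), via ketol 14 (not isolated)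
Conditions: O-tert-butyl-L-threonine (20 mol %), 12 (3 equiv), NMP, 4 °C; then PPTS (20 mol %), 35 °C
Reagents that add atoms: none
Why: The primary amine condenses with the C1' ketone of 11 and, as with other O-silyl hydroxyacetone donors, gives the Z-enamine on the oxygen-bearing side (C1'=C6'), the C11 side being blocked by the decalin; this enamine adds through C6' to 12, which the catalyst's carboxylic acid holds on one enamine face, and hydrolysis releases diketone 13 with the new C5'–C6' bond. The closest known reaction type is the primary-amino-acid-catalysed Michael–aldol (Robinson) annulation, combined with the Z-enamine chemistry of α-silyloxy ketones in amine-catalysed aldol and Michael additions. The only new stereocentre, C6', is set by the catalyst (L-series, acid-directed delivery to the face that gives 6'R); the decalin is four bonds away and should neither help nor hinder. The ring is closed when the amine forms the terminal enamine of the unhindered methyl ketone (C3') and C2' attacks the C1' carbonyl in a 6-enolexo-exo-trig aldol to ketol 14, whose dehydration, assisted by PPTS, gives the conjugated C1'=C2' enone 15. Three selectivities are needed: enamine regiochemistry (secured by the α-oxygen and the neopentyl-like C11), aldol regiochemistry through C2' and not C11 (secured because the amine engages the methyl ketone and because the other closure would build a tetrasubstituted enone against the decalin), and single addition (C6' is tertiary after the first). The configuration at C6' is protected by the absence of strong base, the low temperature and the fact that ring closure takes C6' out of the α-position of a ketone; the reaction is stopped once 13 and 14 are consumed, to limit γ-deprotonation of 15 through its dienamine.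

Step 10
Reactants: 15 (4R)-3-(Dec-methyl)-4-(TBSO)cyclohex-2-en-1-one
Product: 16 (1S,5R,6R)-6-(Dec-methyl)-5-(TBSO)-7-oxabicyclo[4.1.0]heptan-2-one
Conditions: 30% aq. H2O2, NaOH (0.3 equiv), MeOH, 0 °C
Reagents that add atoms: hydrogen peroxide, OO
Why: Weitz–Scheffer epoxidation: hydroperoxide anion adds to C1' and the enolate closes on oxygen; allylic 1,2-strain with the C1' substituent places the C6' silyl ether pseudoaxial, and axial attack anti to it should deliver the oxirane trans to the C6' oxygen, setting C1' and C2' as in 20. The nucleophilic oxidant leaves the electron-rich C7=C8 alkene untouched, and substoichiometric base at 0 °C limits γ-deprotonation at C6'.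

Step 11
Reactants: 16 epoxy ketone
Product: 17 (1S,5R,6R)-6-(Dec-methyl)-5-(TBSO)-2-(trimethylsilyloxy)-7-oxabicyclo[4.1.0]hept-2-ene
Conditions: LiN(iPr)2, TMSCl, THF, −78 °C
Reagents that add atoms: chlorotrimethylsilane, C[Si](C)(C)Cl
Why: Kinetic enolisation with in situ silylation: only C4' offers an unstrained α-deprotonation, since enolisation toward C2' would place an sp2 carbon in the oxirane, and the enolate is trapped as the silyl enol ether before it can attack the epoxide.

Step 12
Reactants: 17 trimethylsilyl enol ether
Product: 18 (1S,5R,6R)-6-(Dec-methyl)-5-(TBSO)-7-oxabicyclo[4.1.0]hept-3-en-2-one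
Conditions: Pd(OAc)2 (1.1 equiv), MeCN, rt
Reagents that add atoms: none
Why: Saegusa–Ito oxidation: the palladium enolate formed from the silyl enol ether undergoes β-hydride elimination from C5' and installs the C4'=C5' double bond; neutral conditions at room temperature spare the oxirane and both TBS ethers.

Step 13
Reactants: 18 epoxy enone; 9 formaldehyde (37% aqueous)
Product: 19 (1S,5R,6R)-6-(Dec-methyl)-3-(hydroxymethyl)-5-(TBSO)-7-oxabicyclo[4.1.0]hept-3-en-2-one
Conditions: DMAP (30 mol %), THF, rt
Reagents that add atoms: none
Why: Morita–Baylis–Hillman reaction: DMAP adds reversibly to C5', the resulting enolate attacks formaldehyde through C4', and loss of DMAP restores the enone; no stereocentre is made or touched, and the weakly basic catalyst should avoid dienolate formation at C6'.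

Step 14
Reactants: 19 bis-silyl ether
Product: 20 epoxypholamin A
Conditions: HF·pyridine, pyridine, THF, 0 °C to rt
Reagents that add atoms: none
Why: Cleavage of both TBS ethers by buffered hydrogen fluoride, conditions under which α,β-epoxy ketones and allylic alcohols are expected to survive; the neopentyl-type primary ether is the slower one and sets the reaction time.

## Compound list

1 | levopimaric acid (abieta-8(14),12-dien-18-oic acid) | CC(C)C1=CC[C@H]2C(=C1)CC[C@H]1[C@](C)(C(=O)O)CCC[C@@]12C | starting material
2 | levopimarol (abieta-8(14),12-dien-18-ol) | CC(C)C1=CC[C@H]2C(=C1)CC[C@H]1[C@](C)(CO)CCC[C@@]12C | intermediate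
3 | 18-(TBSO)abieta-8(14),12-diene | CC(C)C1=CC[C@H]2C(=C1)CC[C@H]1[C@](C)(CO[Si](C)(C)C(C)(C)C)CCC[C@@]12C | intermediate
4 | 2-[(1R,4aR,5R,8aS)-5-(TBSO-methyl)-5,8a-dimethyl-2-oxodecahydronaphthalen-1-yl]acetaldehyde (keto aldehyde) | O=CC[C@H]1C(=O)CC[C@H]2[C@](C)(CO[Si](C)(C)C(C)(C)C)CCC[C@]12C | intermediate
5 | methyl 2-[(1R,4aR,5R,8aS)-5-(TBSO-methyl)-5,8a-dimethyl-2-oxodecahydronaphthalen-1-yl]acetate (keto ester) | COC(=O)C[C@H]1C(=O)CC[C@H]2[C@](C)(CO[Si](C)(C)C(C)(C)C)CCC[C@]12C | intermediate
6 | methyl 2-[(1R,4aR,5R,8aS)-5-(TBSO-methyl)-5,8a-dimethyl-2-(trifluoromethanesulfonyloxy)-1,4,4a,5,6,7,8,8a-octahydronaphthalen-1-yl]acetate (enol triflate) | COC(=O)C[C@H]1C(OS(=O)(=O)C(F)(F)F)=CC[C@H]2[C@](C)(CO[Si](C)(C)C(C)(C)C)CCC[C@]12C | intermediate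
7 | methyl 2-Dec-acetate | CC1=CC[C@H]2[C@](C)(CO[Si](C)(C)C(C)(C)C)CCC[C@]2(C)[C@H]1CC(=O)OC | intermediate
8 | 2-Dec-acetaldehyde | CC1=CC[C@H]2[C@](C)(CO[Si](C)(C)C(C)(C)C)CCC[C@]2(C)[C@H]1CC=O | intermediate
9 | formaldehyde | C=O | starting material
10 | 1-hydroxy-3-Dec-propan-2-one | CC1=CC[C@H]2[C@](C)(CO[Si](C)(C)C(C)(C)C)CCC[C@]2(C)[C@H]1CC(=O)CO | intermediate
11 | 1-(TBSO)-3-Dec-propan-2-one | CC1=CC[C@H]2[C@](C)(CO[Si](C)(C)C(C)(C)C)CCC[C@]2(C)[C@H]1CC(=O)CO[Si](C)(C)C(C)(C)C | intermediate
12 | methyl vinyl ketone | CC(=O)C=C | starting material
13 | (3R)-3-(TBSO)-1-Dec-heptane-2,6-dione (Michael adduct) | CC1=CC[C@H]2[C@](C)(CO[Si](C)(C)C(C)(C)C)CCC[C@]2(C)[C@H]1CC(=O)[C@H](O[Si](C)(C)C(C)(C)C)CCC(C)=O | intermediate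
14 | (4R)-3-(Dec-methyl)-3-hydroxy-4-(TBSO)cyclohexan-1-one (ketol, either configuration at C3) | CC1=CC[C@H]2[C@](C)(CO[Si](C)(C)C(C)(C)C)CCC[C@]2(C)[C@H]1CC1(O)CC(=O)CC[C@H]1O[Si](C)(C)C(C)(C)C | intermediate
15 | (4R)-3-(Dec-methyl)-4-(TBSO)cyclohex-2-en-1-one | CC1=CC[C@H]2[C@](C)(CO[Si](C)(C)C(C)(C)C)CCC[C@]2(C)[C@H]1CC1=CC(=O)CC[C@H]1O[Si](C)(C)C(C)(C)C | intermediate
16 | (1S,5R,6R)-6-(Dec-methyl)-5-(TBSO)-7-oxabicyclo[4.1.0]heptan-2-one | CC1=CC[C@H]2[C@](C)(CO[Si](C)(C)C(C)(C)C)CCC[C@]2(C)[C@H]1C[C@@]12O[C@@H]1C(=O)CC[C@H]2O[Si](C)(C)C(C)(C)C | intermediate
17 | (1S,5R,6R)-6-(Dec-methyl)-5-(TBSO)-2-(trimethylsilyloxy)-7-oxabicyclo[4.1.0]hept-2-ene | CC1=CC[C@H]2[C@](C)(CO[Si](C)(C)C(C)(C)C)CCC[C@]2(C)[C@H]1C[C@@]12O[C@@H]1C(O[Si](C)(C)C)=CC[C@H]2O[Si](C)(C)C(C)(C)C | intermediate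
18 | (1S,5R,6R)-6-(Dec-methyl)-5-(TBSO)-7-oxabicyclo[4.1.0]hept-3-en-2-one | CC1=CC[C@H]2[C@](C)(CO[Si](C)(C)C(C)(C)C)CCC[C@]2(C)[C@H]1C[C@@]12O[C@@H]1C(=O)C=C[C@H]2O[Si](C)(C)C(C)(C)C | intermediate
19 | (1S,5R,6R)-6-(Dec-methyl)-3-(hydroxymethyl)-5-(TBSO)-7-oxabicyclo[4.1.0]hept-3-en-2-one | CC1=CC[C@H]2[C@](C)(CO[Si](C)(C)C(C)(C)C)CCC[C@]2(C)[C@H]1C[C@@]12O[C@@H]1C(=O)C(CO)=C[C@H]2O[Si](C)(C)C(C)(C)C | intermediate
20 | epoxypholamin A, (1S,5R,6S)-5-hydroxy-3-(hydroxymethyl)-6-{[(1S,4aR,5R,8aR)-5-(hydroxymethyl)-2,5,8a-trimethyl-1,4,4a,5,6,7,8,8a-octahydronaphthalen-1-yl]methyl}-7-oxabicyclo[4.1.0]hept-3-en-2-one | CC1=CC[C@H]2[C@](C)(CO)CCC[C@]2(C)[C@H]1C[C@@]12O[C@@H]1C(=O)C(CO)=C[C@H]2O | target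

## Step count and least certain steps

Total: 14 steps. Longest linear sequence: 14 steps (1 to 20; 9 and 12 enter as purchased reagents).

**Step 9 (key step).** The most likely failure is loss of stereochemical fidelity at C6'. Facial selectivity in the conjugate addition may be poor because 11 is more hindered than the small α-silyloxy ketones on which the enamine model rests, and the α-silyloxy centre of 13 may epimerise by re-enolisation before the ring closes; slow enamine formation would also let 12 oligomerise. The fallback replaces catalytic conjugate addition by auxiliary-controlled alkylation. From 11, condensation with (R)-1-amino-2-(methoxymethyl)pyrrolidine gives the RAMP hydrazone F1. Deprotonation with LiN(iPr)2 on the more acidic, less hindered C6' side and alkylation of the azaenolate with 2-(2-iodoethyl)-2-methyl-1,3-dioxolane, a masked form of 12, gives the C6'-alkylated hydrazone F2 under auxiliary control (the antipodal auxiliary corrects the sense if needed). Two-phase oxalic acid cleavage removes the auxiliary to give the keto ketal F3, and PPTS in wet acetone unmasks the methyl ketone, which returns the material to 13. This is closed to 15 with the amino acid and PPTS as in the second stage of step 9.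

**Step 3.** The most likely failure is incomplete cleavage of the second double bond, which becomes part of an electron-poor enone or enoate after the first cleavage, together with base-induced degradation of the partly cleaved material in the alkaline medium. The fallback separates cleavage from oxidation. From 3, ozonolysis in neutral CH2Cl2/MeOH with Me2S work-up gives 4, which is now isolated; NaClO2/NaH2PO4 oxidation with 2-methyl-2-butene gives the keto acid F4, and esterification with Me3SiCHN2 returns to 5.

**Step 7.** The most likely failure is that self-condensation of 8 and oligomerisation of formaldehyde outrun the crossed acyloin reaction, because the β-branched aldehyde forms its Breslow intermediate slowly. The fallback builds the C1'–C6' bond by a Grignard addition. From 8, addition of (iPrO)Me2SiCH2MgCl gives the β-hydroxy silane F5; Tamao oxidation (H2O2, KF, KHCO3), which does not epoxidise the alkene, gives the 1,2-diol F6. Selective silylation of the primary hydroxyl gives the secondary alcohol F7, and Dess–Martin oxidation returns to 11, bypassing 10.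

**Step 10.** The most likely failure is sluggish conjugate addition of hydroperoxide to the fully substituted C1', which would leave time for γ-deprotonation at C6' and for attack on the wrong face. The fallback uses hydroxyl-directed epoxidation. From 15, Luche reduction (NaBH4, CeCl3·7H2O, MeOH, −78 °C) should give, by axial hydride delivery anti to the pseudoaxial silyl ether, the cis-1,4 allylic alcohol F8. Mitsunobu inversion with 4-nitrobenzoic acid (PPh3, DIAD) gives the trans ester F9, and methanolysis (K2CO3, MeOH) the trans allylic alcohol F10, whose C3' hydroxyl lies on the face opposite the C6' silyl ether. VO(acac)2-catalysed epoxidation with tert-butyl hydroperoxide, directed by the allylic hydroxyl and indifferent to the isolated C7=C8 alkene, gives the epoxy alcohol F11 with the oxirane syn to the C3' hydroxyl and hence anti to the C6' oxygen. Dess–Martin oxidation returns to 16.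

**Step 13.** The most likely failure is slow addition of the nucleophilic catalyst to C5', which is hindered by the adjacent silyl ether, so that base-induced opening of the oxirane through the C6' dienolate and aromatisation take over. The fallback is halogenation and cross-coupling. From 18, I2 and pyridine in CH2Cl2 give the α-iodo enone F12, and Stille coupling with (tributylstannyl)methanol (Pd(PPh3)4, CuI, DMF, rt) under neutral conditions returns to 19.

## Further compounds

F1 | step 9 | RAMP hydrazone of 11, N-[(2R)-2-(methoxymethyl)pyrrolidin-1-yl]imine at C1' (C=N geometry not defined) | CC1=CC[C@H]2[C@](C)(CO[Si](C)(C)C(C)(C)C)CCC[C@]2(C)[C@H]1CC(CO[Si](C)(C)C(C)(C)C)=NN1CCC[C@@H]1COC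
F2 | step 9 | C6'-alkylated RAMP hydrazone, (6'R)-silyl ether carrying a 2-(2-methyl-1,3-dioxolan-2-yl)ethyl group on C6' | CC1=CC[C@H]2[C@](C)(CO[Si](C)(C)C(C)(C)C)CCC[C@]2(C)[C@H]1CC(=NN1CCC[C@@H]1COC)[C@H](O[Si](C)(C)C(C)(C)C)CCC1(C)OCCO1
F3 | step 9 | (3R)-3-(TBSO)-1-Dec-5-(2-methyl-1,3-dioxolan-2-yl)pentan-2-one (keto ketal) | CC1=CC[C@H]2[C@](C)(CO[Si](C)(C)C(C)(C)C)CCC[C@]2(C)[C@H]1CC(=O)[C@H](O[Si](C)(C)C(C)(C)C)CCC1(C)OCCO1
F4 | step 3 | 2-[(1R,4aR,5R,8aS)-5-(TBSO-methyl)-5,8a-dimethyl-2-oxodecahydronaphthalen-1-yl]acetic acid (keto acid) | OC(=O)C[C@H]1C(=O)CC[C@H]2[C@](C)(CO[Si](C)(C)C(C)(C)C)CCC[C@]12C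
F5 | step 7 | 1-Dec-3-[dimethyl(propan-2-yloxy)silyl]propan-2-ol (carbinol epimers) | CC1=CC[C@H]2[C@](C)(CO[Si](C)(C)C(C)(C)C)CCC[C@]2(C)[C@H]1CC(O)C[Si](C)(C)OC(C)C
F6 | step 7 | 3-Dec-propane-1,2-diol (carbinol epimers) | CC1=CC[C@H]2[C@](C)(CO[Si](C)(C)C(C)(C)C)CCC[C@]2(C)[C@H]1CC(O)CO
F7 | step 7 | 1-(TBSO)-3-Dec-propan-2-ol (carbinol epimers) | CC1=CC[C@H]2[C@](C)(CO[Si](C)(C)C(C)(C)C)CCC[C@]2(C)[C@H]1CC(O)CO[Si](C)(C)C(C)(C)C
F8 | step 10 | (1S,4R)-3-(Dec-methyl)-4-(TBSO)cyclohex-2-en-1-ol (cis allylic alcohol) | CC1=CC[C@H]2[C@](C)(CO[Si](C)(C)C(C)(C)C)CCC[C@]2(C)[C@H]1CC1=C[C@@H](O)CC[C@H]1O[Si](C)(C)C(C)(C)C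
F9 | step 10 | (1R,4R)-3-(Dec-methyl)-4-(TBSO)cyclohex-2-en-1-yl 4-nitrobenzoate (trans ester) | CC1=CC[C@H]2[C@](C)(CO[Si](C)(C)C(C)(C)C)CCC[C@]2(C)[C@H]1CC1=C[C@H](OC(=O)c2ccc(cc2)[N+](=O)[O-])CC[C@H]1O[Si](C)(C)C(C)(C)C
F10 | step 10 | (1R,4R)-3-(Dec-methyl)-4-(TBSO)cyclohex-2-en-1-ol (trans allylic alcohol) | CC1=CC[C@H]2[C@](C)(CO[Si](C)(C)C(C)(C)C)CCC[C@]2(C)[C@H]1CC1=C[C@H](O)CC[C@H]1O[Si](C)(C)C(C)(C)C
F11 | step 10 | (1R,2R,5R,6R)-6-(Dec-methyl)-5-(TBSO)-7-oxabicyclo[4.1.0]heptan-2-ol (epoxy alcohol) | CC1=CC[C@H]2[C@](C)(CO[Si](C)(C)C(C)(C)C)CCC[C@]2(C)[C@H]1C[C@@]12O[C@@H]1[C@H](O)CC[C@H]2O[Si](C)(C)C(C)(C)C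
F12 | step 13 | (1S,5R,6R)-6-(Dec-methyl)-3-iodo-5-(TBSO)-7-oxabicyclo[4.1.0]hept-3-en-2-one (α-iodo enone) | CC1=CC[C@H]2[C@](C)(CO[Si](C)(C)C(C)(C)C)CCC[C@]2(C)[C@H]1C[C@@]12O[C@@H]1C(=O)C(I)=C[C@H]2O[Si](C)(C)C(C)(C)C
A1 | alternative 1 | cross-conjugated C6'-keto quinone monoketal (C3' threo-hydrobenzoin ketal, CH2OTBS on C4', Dec-methyl on C1'; hand of the hydrobenzoin not drawn here or in A2) | CC1=CC[C@H]2[C@](C)(CO[Si](C)(C)C(C)(C)C)CCC[C@]2(C)[C@H]1CC1=CC2(OC(c3ccccc3)C(c3ccccc3)O2)C(CO[Si](C)(C)C(C)(C)C)=CC1=O
A2 | alternative 1 | C1',C2'-epoxy quinone monoketal | CC1=CC[C@H]2[C@](C)(CO[Si](C)(C)C(C)(C)C)CCC[C@]2(C)[C@H]1C[C@@]12O[C@@H]1C3(OC(c4ccccc4)C(c4ccccc4)O3)C(CO[Si](C)(C)C(C)(C)C)=CC2=O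
A3 | alternative 2 | 2-(Dec-methyl)-5-(TBSO-methyl)cyclohexa-1,3-diene | CC1=CC[C@H]2[C@](C)(CO[Si](C)(C)C(C)(C)C)CCC[C@]2(C)[C@H]1CC1=CC[C@@H](CO[Si](C)(C)C(C)(C)C)C=C1
A4 | alternative 2 | 2,3-dioxabicyclo[2.2.2]octene endoperoxide | CC1=CC[C@H]2[C@](C)(CO[Si](C)(C)C(C)(C)C)CCC[C@]2(C)[C@H]1CC1=C[C@H]2OO[C@@H]1C[C@H]2CO[Si](C)(C)C(C)(C)C
A5 | alternative 3 | open-chain epoxy dienone (C6' vinyl carbinol TBS ether, C3' 2-(TBSO-methyl)vinyl ketone) | CC1=CC[C@H]2[C@](C)(CO[Si](C)(C)C(C)(C)C)CCC[C@]2(C)[C@H]1C[C@]1(O[C@@H]1C(=O)C(=C)CO[Si](C)(C)C(C)(C)C)[C@@H](C=C)O[Si](C)(C)C(C)(C)C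
A6 | alternative 3 | tris-TBS ether of 20 | CC1=CC[C@H]2[C@](C)(CO[Si](C)(C)C(C)(C)C)CCC[C@]2(C)[C@H]1C[C@@]12O[C@@H]1C(=O)C(CO[Si](C)(C)C(C)(C)C)=C[C@H]2O[Si](C)(C)C(C)(C)C
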